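How high does the open intermediate climb in this flask, and when, given that it forms from the substrate and is drawn off into target?

| setting | beta | flask |
|---|---|---|
| substrate | 1.7 M | 1.7 M |
| partner | 0.95 equiv | 0.950 equiv |
| remark | the very flask that is asked about, followed so far |  |
| time |  | 40 h |

beta run (percent of the substrate charged)

| time / h | open intermediate / % | target / % |
|---|---|---|
| 0.133 | 29.0 | 2.2 |
| 0.250 | 40.0 | 6.9 |
| 0.667 | 43.2 | 27.2 |
| 1.33 | 38.4 | 43.4 |
| 3.00 | 33.5 | 50.9 |
| 8.00 | 32.8 | 51.8 |

(scatter of a reading: 0.3 percentage points)

1. the moment within 40 h at which there is most open intermediate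
2. the amount of open intermediate, in percent of the substrate charged, at that time

- the numbers in the tables scatter by 0.3 percentage points (one standard deviation)

The beta run looks odd: 0.95 equiv of partner was charged, yet target stands flat at 51.8% after 8.00 h while 32.8% of open intermediate stays beside it. This reckoning, which is separate from the forecast, counts whatever is not target as a pool of substrate and open intermediate. The open share, the part of that pool standing open at rest, reads 0.680 at 8.00 h:

f = c(open intermediate) / (c(open intermediate) + c(substrate))

Through the beta run, the share reads 0.430, 0.593, 0.678 and 0.682 at 0.250 h, 0.667 h, 1.33 h and 3.00 h. It climbs and then holds, which this reckoning takes as the pool's resting split. The two numbers go together if partner stopped reaching target, but partner was not read. At 0.667 h, f times the pool gives 49.5%, and the reading is lower, 43.2%. That reading stands above those at 0.250 h and 1.33 h, so this reckoning puts the peak between those two times.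

The forecast gives 0.45 h (0.36 h to 0.56 h) and 44.8% (43.9% to 45.8%): “Formation flux balances drain to target near 0.45 h”.

The flask peaks at 44.3% after 0.474 h, inside both ranges.

    open intermediate + second intermediate → target (k = 5.40 × 10⁻⁴ M⁻¹ s⁻¹)
    2 second intermediate → homo product (k = 3.60 × 10⁻⁴ M⁻¹ s⁻¹)
    partner → second intermediate (k = 9.90 × 10⁻⁴ s⁻¹)
    substrate ⇌ open intermediate (K = 2.20, k = 8.40 × 10⁻⁴ s⁻¹)

At that peak the flask holds 18.8% target, so its share is 0.546, lower than f, and f times its pool gives 55.2%. After 40.0 h the flask has 0% of its partner, the limiting reagent, and 0.365 M homo product. The neighbour charged with 0.380 equiv of partner ends with 28.7% target; f gives it 48.5% open intermediate, and it holds 49.0%.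

The numbers in the tables are simulated for an exercise; noise was put on by code.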